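## Retrosynthetic overview
1. The ketone is made last, from the triethylsilyl (TES) ether of the corresponding alcohol. The α-methyl centre therefore never sits next to a C=O while it is still attached to a long polyene.
2. Cyclohexadiene ring: the bond between the quaternary carbon and the neighbouring CH is cut (retro-6π) back to the open-chain polyene. The flat all-E tetraenyl pyrone is the substrate. Its 4Z isomer is made and consumed in one flask by triplet-sensitised E-to-Z isomerisation followed by thermal disrotatory closure.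
3. The all-E tetraene comes from a 2-ethyl-γ-pyrone and an all-E trienal by vinylogous aldol condensation.
4. The pyrone comes from lactonisation of a linear tripropionate 3,5-diketo ester, then O-methylation. The trienal comes from L-proline dimerisation of propanal followed by three Wittig homologations.
5. Ring order: pyrone ring first (step 6), carbocycle second (step 9).

Assumption: the SMILES is read as ring (1R,6S) with pyrone and alkenyl cis, side chain (2E,4R). Compounds 1, 4, 8 and 9 and all reagents are bought, and all polyenes are handled in amber glassware.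

## Route

Step 1
Reactants: 1 propanal (2 equiv)
Product: 3 (2S,3S)-2-methyl-3-(triethylsilyloxy)pentanal, via (2S,3S)-3-hydroxy-2-methylpentanal 2 (not isolated)
Conditions: L-proline (10 mol %), DMF, 4 °C, 12 h; then imidazole, TESCl, 0 °C
Reagents that add atoms: chlorotriethylsilane (TESCl) CC[Si](Cl)(CC)CC
Why: The proline-catalysed direct aldehyde–aldehyde aldol reaction (enamine catalysis, hydrogen-bonded chair-like transition state) gives the anti (2S,3S) dimer in about 4:1 dr and at least 98% ee, C2 being the future (R) side-chain centre; silylation in the same DMF solution avoids isolating the labile hydroxy aldehyde, and the minor syn isomer is removed by chromatography at 3 or 5.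

Step 2
Reactants: 3 (2S,3S)-2-methyl-3-(triethylsilyloxy)pentanal; 4 2-(triphenyl-λ5-phosphanylidene)propanal
Product: 5 (2E,4R,5S)-2,4-dimethyl-5-(triethylsilyloxy)hept-2-enal
Conditions: PhMe, 80 °C, 16 h
Reagents that add atoms: none
Why: Wittig olefination with a stabilised, essentially non-basic formyl ylide gives the E-trisubstituted enal (above 95:5) directly at the aldehyde oxidation level and does not epimerise the α-centre (the descriptor changes from S to R only because the priorities change).

Step 3
Reactants: 5 (2E,4R,5S)-2,4-dimethyl-5-(triethylsilyloxy)hept-2-enal; 4 2-(triphenyl-λ5-phosphanylidene)propanal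
Product: 6 (2E,4E,6R,7S)-2,4,6-trimethyl-7-(triethylsilyloxy)nona-2,4-dienal
Conditions: PhMe, 110 °C, 24 h
Reagents that add atoms: none
Why: A second Wittig olefination with the same stabilised ylide adds one more E-configured propionate-type unit; the silyl ether and both stereocentres take no part.

Step 4
Reactants: 6 (2E,4E,6R,7S)-2,4,6-trimethyl-7-(triethylsilyloxy)nona-2,4-dienal; 4 2-(triphenyl-λ5-phosphanylidene)propanal (2 equiv)
Product: 7 (2E,4E,6E,8R,9S)-2,4,6,8-tetramethyl-9-(triethylsilyloxy)undeca-2,4,6-trienal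
Conditions: PhMe, 110 °C, 48 h
Reagents that add atoms: none
Why: The third Wittig olefination is slower because the dienal is deactivated, but it stays E-selective, and the all-E trienal cannot coil, so it survives the heating.

Step 5
Reactants: 8 methyl 2-methyl-3-oxopentanoate; 9 N-methoxy-N-methylpropanamide
Product: 11 methyl 2,4-dimethyl-3,5-dioxoheptanoate (stereoisomer and tautomer mixture), via dilithium dianion 10 (not isolated)
Conditions: LiN(iPr)2 (2.1 equiv), THF, −78 to 0 °C; 9, −78 to 0 °C; 1 M HCl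
Reagents that add atoms: none
Why: In this Claisen-type C-acylation the more reactive terminal carbanion (C4) of the β-keto ester dianion attacks the Weinreb amide, whose chelated adduct stops over-addition and proton quench; the two stereocentres formed are irrelevant because both become sp2 in step 6.

Step 6
Reactants: 11 methyl 2,4-dimethyl-3,5-dioxoheptanoate
Product: 12 6-ethyl-4-hydroxy-3,5-dimethyl-2H-pyran-2-one
Conditions: DBU (1.5 equiv), PhMe, 80 °C; 1 M HCl wash
Reagents that add atoms: none
Why: The C5 enolate oxygen lactonises onto the methyl ester (intramolecular acyl substitution), which is the ring closure by which a linear triketide becomes a pyrone, and formation of the aromatic-like hydroxypyrone drives it.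

Step 7
Reactants: 12 6-ethyl-4-hydroxy-3,5-dimethyl-2H-pyran-2-one
Product: 13 2-ethyl-6-methoxy-3,5-dimethyl-4H-pyran-4-one
Conditions: MeOTf (1.2 equiv), CH2Cl2, 0 °C to rt
Reagents that add atoms: methyl trifluoromethanesulfonate (MeOTf) COS(=O)(=O)C(F)(F)F
Why: In this regioselective O-alkylation the hard methylating agent attacks the most basic oxygen (the lactone C=O) to give a 2-methoxy-4-hydroxypyrylium ion, which loses its proton and leaves the α-methoxy-γ-pyrone rather than the 4-methoxy-α-pyrone.

Step 8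
Reactants: 13 2-ethyl-6-methoxy-3,5-dimethyl-4H-pyran-4-one; 7 (2E,4E,6E,8R,9S)-2,4,6,8-tetramethyl-9-(triethylsilyloxy)undeca-2,4,6-trienal
Product: 17 2-methoxy-3,5-dimethyl-6-[(2E,4E,6E,8E,10R,11S)-4,6,8,10-tetramethyl-11-(triethylsilyloxy)trideca-2,4,6,8-tetraen-2-yl]-4H-pyran-4-one, via lithiated pyrone 14 (not isolated), via lithium aldolate 15 (not isolated), via allylic mesylate 16 (not isolated)
Conditions: LiN(SiMe3)2, THF, −78 °C; 7, −78 °C, 1 h; MsCl, −78 to 0 °C; DBU, 0 °C to rt
Reagents that add atoms: none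
Why: In this vinylogous aldol condensation the extended enolate formed at the ethyl CH2 adds 1,2 to the aldehyde, and E1cB-type loss of the very labile trienylic mesylate gives the more stable E alkene (pyrone trans to the chain); no stereocentre remains from the aldol, and C10 and C11 are untouched.

Step 9
Reactants: 17 all-E tetraenyl pyrone TES ether
Product: 19 2-methoxy-3,5-dimethyl-6-{(1R,6S)-1,3,5-trimethyl-6-[(2E,4R,5S)-4-methyl-5-(triethylsilyloxy)hept-2-en-2-yl]cyclohexa-2,4-dien-1-yl}-4H-pyran-4-one, via (2E,4Z,6E,8E)-tetraene 18 (not isolated)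
Conditions: Ru(bpy)3(PF6)2 (2 mol %), 450 nm LED, degassed MeCN (0.01 M), 75 °C, Ar, 12–24 h
Reagents that add atoms: none
Why: Proposed new method: excited Ru(bpy)3(PF6)2 (triplet energy about 46 kcal/mol) passes its energy to the tetraenyl pyrone (estimated below 42 kcal/mol), whose relaxed triplet is twisted about an inner C=C bond and decays to E/Z mixtures without populating the singlet state that would close in the conrotatory sense; only isomers with an inner Z bond can coil, and the 4Z isomer 18 is drained irreversibly at 75 °C by a thermal disrotatory 6π electrocyclisation (C2–C7 bond) that turns the two outward groups (pyrone on C2, alkenyl on C7) onto the same face and so fixes the cis (1R*,6S*) relationship, while the product, whose cyclohexadiene chromophore lies near 52 kcal/mol, is no longer sensitised and cannot go on to the bicyclo[3.1.0]hexene; the absolute sense is decided only by the resident C10/C11 centres, so a dr of about 1:1 to 2:1 is expected and the (1S,6R) diastereomer is removed by chromatography, leaving 19 as a single enantiomer; the closest known reaction types are triplet-sensitised contra-thermodynamic E-to-Z isomerisation of conjugated alkenes and the PdCl2(MeCN)2- or sunlight-triggered isomerisation/electrocyclisation of all-E polyenyl pyrones.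

Step 10
Reactants: 19 cyclohexadienyl pyrone TES ether
Product: 21 2-methoxy-3,5-dimethyl-6-{(1R,6S)-1,3,5-trimethyl-6-[(2E,4R)-4-methyl-5-oxohept-2-en-2-yl]cyclohexa-2,4-dien-1-yl}-4H-pyran-4-one (target), via free alcohol 20 (not isolated)
Conditions: IBX (3 equiv), DMSO, 25 °C, 12–24 h
Reagents that add atoms: none
Why: IBX in DMSO cleaves triethylsilyl ethers and then oxidises the freed secondary alcohol in the same flask (hypervalent-iodine alcohol oxidation); the medium contains no base, so the (4R) α-methyl β,γ-unsaturated ketone is neither epimerised nor conjugated, and the quaternary ring carbon rules out aromatisation.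

## Compound list
1 | propanal | CCC=O | starting material
2 | (2S,3S)-3-hydroxy-2-methylpentanal | O=C[C@@H](C)[C@@H](O)CC | intermediate
3 | (2S,3S)-2-methyl-3-(triethylsilyloxy)pentanal | O=C[C@@H](C)[C@@H](O[Si](CC)(CC)CC)CC | intermediate
4 | 2-(triphenyl-λ5-phosphanylidene)propanal | CC(C=O)=P(c1ccccc1)(c1ccccc1)c1ccccc1 | starting material
5 | (2E,4R,5S)-2,4-dimethyl-5-(triethylsilyloxy)hept-2-enal | O=C/C(C)=C/[C@@H](C)[C@@H](O[Si](CC)(CC)CC)CC | intermediate
6 | (2E,4E,6R,7S)-2,4,6-trimethyl-7-(triethylsilyloxy)nona-2,4-dienal | O=C/C(C)=C/C(C)=C/[C@@H](C)[C@@H](O[Si](CC)(CC)CC)CC | intermediate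
7 | (2E,4E,6E,8R,9S)-2,4,6,8-tetramethyl-9-(triethylsilyloxy)undeca-2,4,6-trienal | O=C/C(C)=C/C(C)=C/C(C)=C/[C@@H](C)[C@@H](O[Si](CC)(CC)CC)CC | intermediate
8 | methyl 2-methyl-3-oxopentanoate (racemic) | CCC(=O)C(C)C(=O)OC | starting material
9 | N-methoxy-N-methylpropanamide | CCC(=O)N(C)OC | starting material
10 | dilithium dianion of 8 (deprotonated at C2 and C4) | [Li+].[Li+].CC=C([O-])C(C)=C([O-])OC | intermediate
11 | methyl 2,4-dimethyl-3,5-dioxoheptanoate | CCC(=O)C(C)C(=O)C(C)C(=O)OC | intermediate
12 | 6-ethyl-4-hydroxy-3,5-dimethyl-2H-pyran-2-one | CCc1oc(=O)c(C)c(O)c1C | intermediate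
13 | 2-ethyl-6-methoxy-3,5-dimethyl-4H-pyran-4-one | CCc1oc(OC)c(C)c(=O)c1C | intermediate
14 | lithium extended enolate of 13 (deprotonated at the ethyl CH2) | [Li+].CC=C1OC(OC)=C(C)C([O-])=C1C | intermediate
15 | lithium (4E,6E,8E,10R,11S)-2-(6-methoxy-3,5-dimethyl-4-oxo-4H-pyran-2-yl)-4,6,8,10-tetramethyl-11-(triethylsilyloxy)trideca-4,6,8-trien-3-olate (C2/C3 epimers) | [Li+].COc1oc(C(C)C([O-])/C(C)=C/C(C)=C/C(C)=C/[C@@H](C)[C@@H](O[Si](CC)(CC)CC)CC)c(C)c(=O)c1C | intermediate
16 | the corresponding trideca-4,6,8-trien-3-yl methanesulfonate (C2/C3 epimers) | COc1oc(C(C)C(OS(C)(=O)=O)/C(C)=C/C(C)=C/C(C)=C/[C@@H](C)[C@@H](O[Si](CC)(CC)CC)CC)c(C)c(=O)c1C | intermediate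
17 | 2-methoxy-3,5-dimethyl-6-[(2E,4E,6E,8E,10R,11S)-4,6,8,10-tetramethyl-11-(triethylsilyloxy)trideca-2,4,6,8-tetraen-2-yl]-4H-pyran-4-one | COc1oc(/C(C)=C/C(C)=C/C(C)=C/C(C)=C/[C@@H](C)[C@@H](O[Si](CC)(CC)CC)CC)c(C)c(=O)c1C | intermediate
18 | (2E,4Z,6E,8E,10R,11S) isomer of 17 | COc1oc(/C(C)=C/C(C)=C\C(C)=C\C(C)=C\[C@@H](C)[C@@H](O[Si](CC)(CC)CC)CC)c(C)c(=O)c1C | intermediate
19 | 2-methoxy-3,5-dimethyl-6-{(1R,6S)-1,3,5-trimethyl-6-[(2E,4R,5S)-4-methyl-5-(triethylsilyloxy)hept-2-en-2-yl]cyclohexa-2,4-dien-1-yl}-4H-pyran-4-one | CC[C@H](O[Si](CC)(CC)CC)[C@H](C)/C=C(\C)[C@H]1C(C)=CC(C)=C[C@@]1(C)c1oc(OC)c(C)c(=O)c1C | intermediate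
20 | 6-{(1R,6S)-6-[(2E,4R,5S)-5-hydroxy-4-methylhept-2-en-2-yl]-1,3,5-trimethylcyclohexa-2,4-dien-1-yl}-2-methoxy-3,5-dimethyl-4H-pyran-4-one | CC[C@H](O)[C@H](C)/C=C(\C)[C@H]1C(C)=CC(C)=C[C@@]1(C)c1oc(OC)c(C)c(=O)c1C | intermediate
21 | 2-methoxy-3,5-dimethyl-6-{(1R,6S)-1,3,5-trimethyl-6-[(2E,4R)-4-methyl-5-oxohept-2-en-2-yl]cyclohexa-2,4-dien-1-yl}-4H-pyran-4-one | CCC(=O)[C@H](C)/C=C(\C)[C@H]1C(C)=CC(C)=C[C@@]1(C)c1oc(OC)c(C)c(=O)c1C | target

## Step count and weak points
Total step count: 10. Longest linear sequence: 7 (steps 1, 2, 3, 4, 8, 9, 10).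

**Step 9 (most likely to fail).**
- Sensitised scrambling is not confined to the C4=C5 bond. A 6Z isomer could close between C4 and C9.
- A 4Z,6Z isomer could run an 8π/6π sequence to a bicyclo[4.2.0]octadiene.
- A reversible [1,7]-hydrogen shift from the inward methyl may slow the closure.
- The facial bias from C10/C11 is small.

The fallback gives up the in-flask isomerisation and builds the Z bond by olefination. It sets out from dienal 6 and comes back at tetraene 18, and so at 19. Dienal 6 is treated with ethyl 2-[bis(2,2,2-trifluoroethoxy)phosphoryl]propanoate, KN(SiMe3)2 and 18-crown-6 at −78 °C (Still–Gennari olefination) to give the ethyl (2Z,4E,6E)-trienoate F1. This is reduced with iBu2AlH to the (2Z)-trienol F2 and oxidised with MnO2 at 0 °C in the dark to the (2Z)-trienal F3. Lithiated pyrone 14 is added to give the lithium aldolate F4, which is trapped with MsCl as the mesylate F5 and eliminated with DBU. This delivers 18 as a defined compound, which is simply heated in toluene at 80–100 °C in the dark to give 19 and its separable ring diastereomer.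

**Step 8.**
- The aldol addition of the extended enolate is reversible.
- The trienylic mesylate may ionise to allylic chlorides or give E/Z mixtures.

The fallback makes the pyrone last, on the finished polyene. It sets out from trienal 7 and comes back at 17. One more Wittig reaction of 7 with 4 gives the all-E tetraenal F6. Addition of dianion 10 gives the hydroxy keto ester F7, and Dess–Martin periodinane gives the 3,5-diketo ester F8. DBU closes this to the tetraenyl hydroxy-α-pyrone F9. MeOTf, buffered by 2,6-di-tert-butylpyridine, then gives 17.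

**Step 10.**
- The hindered secondary TES ether may cleave slowly.
- The acidity of IBX over a long reaction time could epimerise or conjugate the β,γ-enone.

The fallback separates the two events and changes both chemistries. It sets out from 19 and comes back at 21. HF·pyridine in THF at 0 °C gives alcohol 20, now isolated, which offers a second and easier chance to remove the ring diastereomer. Dess–Martin periodinane with NaHCO3 in CH2Cl2 at 0 °C then gives 21. This detour makes no compound outside the list (entry F0).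

## Further compounds
F1 | step 9 | ethyl (2Z,4E,6E,8R,9S)-2,4,6,8-tetramethyl-9-(triethylsilyloxy)undeca-2,4,6-trienoate | CCOC(=O)/C(C)=C\C(C)=C\C(C)=C\[C@@H](C)[C@@H](O[Si](CC)(CC)CC)CC
F2 | step 9 | (2Z,4E,6E,8R,9S)-2,4,6,8-tetramethyl-9-(triethylsilyloxy)undeca-2,4,6-trien-1-ol | OC/C(C)=C\C(C)=C\C(C)=C\[C@@H](C)[C@@H](O[Si](CC)(CC)CC)CC
F3 | step 9 | (2Z,4E,6E,8R,9S)-2,4,6,8-tetramethyl-9-(triethylsilyloxy)undeca-2,4,6-trienal | O=C/C(C)=C\C(C)=C\C(C)=C\[C@@H](C)[C@@H](O[Si](CC)(CC)CC)CC
F4 | step 9 | lithium (4Z,6E,8E,10R,11S)-2-(6-methoxy-3,5-dimethyl-4-oxo-4H-pyran-2-yl)-4,6,8,10-tetramethyl-11-(triethylsilyloxy)trideca-4,6,8-trien-3-olate (C2/C3 epimers) | [Li+].COc1oc(C(C)C([O-])/C(C)=C\C(C)=C\C(C)=C\[C@@H](C)[C@@H](O[Si](CC)(CC)CC)CC)c(C)c(=O)c1C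
F5 | step 9 | the corresponding (4Z,6E,8E)-trideca-4,6,8-trien-3-yl methanesulfonate (C2/C3 epimers) | COc1oc(C(C)C(OS(C)(=O)=O)/C(C)=C\C(C)=C\C(C)=C\[C@@H](C)[C@@H](O[Si](CC)(CC)CC)CC)c(C)c(=O)c1C
F6 | step 8 | (2E,4E,6E,8E,10R,11S)-2,4,6,8,10-pentamethyl-11-(triethylsilyloxy)trideca-2,4,6,8-tetraenal | O=C/C(C)=C/C(C)=C/C(C)=C/C(C)=C/[C@@H](C)[C@@H](O[Si](CC)(CC)CC)CC
F7 | step 8 | methyl (6E,8E,10E,12E,14R,15S)-5-hydroxy-2,4,6,8,10,12,14-heptamethyl-3-oxo-15-(triethylsilyloxy)heptadeca-6,8,10,12-tetraenoate (C2/C4/C5 epimers) | COC(=O)C(C)C(=O)C(C)C(O)/C(C)=C/C(C)=C/C(C)=C/C(C)=C/[C@@H](C)[C@@H](O[Si](CC)(CC)CC)CC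
F8 | step 8 | methyl (6E,8E,10E,12E,14R,15S)-2,4,6,8,10,12,14-heptamethyl-3,5-dioxo-15-(triethylsilyloxy)heptadeca-6,8,10,12-tetraenoate | COC(=O)C(C)C(=O)C(C)C(=O)/C(C)=C/C(C)=C/C(C)=C/C(C)=C/[C@@H](C)[C@@H](O[Si](CC)(CC)CC)CC
F9 | step 8 | 4-hydroxy-3,5-dimethyl-6-[(2E,4E,6E,8E,10R,11S)-4,6,8,10-tetramethyl-11-(triethylsilyloxy)trideca-2,4,6,8-tetraen-2-yl]-2H-pyran-2-one | O=c1oc(/C(C)=C/C(C)=C/C(C)=C/C(C)=C/[C@@H](C)[C@@H](O[Si](CC)(CC)CC)CC)c(C)c(O)c1C
F0 | step 10 | none | none
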